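The plan cuts both aryl–C1' bonds at once. In each aromatic ring (A, A') the quaternary cyclopentane carbon C1' sits on C3. This is the only open ortho position of the oxygen on C2, because C1 carries the second oxygen and the para carbon C5 carries the CH2CH2 bridge. A two-directional aromatic Claisen rearrangement therefore has a single outlet per ring. It slides each O-bound (S)-3-methylcyclopent-2-enyl unit across one face of its five-membered ring. Two C–C bonds and both quaternary stereocentres thus arise in one operation from easily set carbinol centres. The precursor is the twofold-symmetric bis(cyclopentenyl) ether of a vanillin-derived bibenzyl bisphenol. The gem-dimethyl group is added later at C5', the saturated ring neighbour of C1'.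

Key step: step 5

Numbering: aromatic rings as in the target (C1–O, C2–O, C3–cyclopentyl, C5–bridge). After the rearrangement the five-membered ring is C1' (quaternary), C2'=C3', C4'H2, C5'H2.

Remark (assumption): in every two-directional step the two identical halves react in turn under the same conditions. Half-converted or partly alkylated species are not numbered, and in-flask intermediates are drawn with both halves at the same stage.

Remark (descriptors): the spatial arrangement at C1' never changes after the rearrangement. Its CIP label reads R from the rearrangement product to the saturated diketone and S after deoxygenation, only because the ranking of its neighbours changes.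

Remark (purity): because two alcohol units are joined, most of the minor alcohol enantiomer ends up in the meso diastereomer. This isomer is to be removed by crystallisation or preparative HPLC at the bis-enone or diketone stage.

Step 1
Reactants: 1 4-(benzyloxy)-3-methoxybenzaldehyde (O-benzylvanillin, two molecules)
Product: 2 (E)-1,2-bis[4-(benzyloxy)-3-methoxyphenyl]ethene
Conditions: TiCl4, Zn dust, THF, reflux
Reagents that add atoms: none
Why: McMurry reductive coupling of an electron-rich aryl aldehyde by low-valent titanium, which benzyl and methyl aryl ethers tolerate; it should give mainly the E-stilbene, and the alkene geometry is erased in step 2.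

Step 2
Reactants: 2 (E)-1,2-bis[4-(benzyloxy)-3-methoxyphenyl]ethene
Product: 3 4,4'-(ethane-1,2-diyl)bis(2-methoxyphenol)
Conditions: H2 (1 atm), 10% Pd/C, THF–EtOH, rt
Reagents that add atoms: none
Why: Heterogeneous catalytic hydrogenation saturates the stilbene C=C and hydrogenolyses both O-benzyl groups in the same operation, while the aryl methyl ethers are inert; no stereocentre is formed.

Step 3
Reactants: 4 3-methylcyclopent-2-en-1-one
Product: 5 (R)-3-methylcyclopent-2-en-1-ol
Conditions: (S)-Me-CBS oxazaborolidine (C18H20BNO, 10 mol %), BH3·SMe2, THF, −20 °C; MeOH, then aq. NaHCO3; kept as a dried PhMe solution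
Reagents that add atoms: none
Why: Corey–Bakshi–Shibata reduction, in which the ketone binds to the catalyst–borane complex with its sp2 arm (C2=C3) in the place of the large substituent, so hydride is delivered 1,2 to one carbonyl face and sets C1 as R, the same sense in which this catalyst antipode turns aryl methyl ketones into R alcohols; the base-buffered work-up protects the volatile, acid-labile allylic alcohol.

Step 4
Reactants: 3 4,4'-(ethane-1,2-diyl)bis(2-methoxyphenol); 5 (R)-3-methylcyclopent-2-en-1-ol (slight excess over two equivalents)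
Product: 7 1,2-bis{3-methoxy-4-[(1S)-3-methylcyclopent-2-en-1-yl]oxyphenyl}ethane, via alkoxyphosphonium ion 6 (not isolated)
Conditions: PPh3, DIAD, THF–PhMe, −20 to 0 °C; chromatography on Et3N-deactivated silica
Reagents that add atoms: none
Why: Mitsunobu etherification, in which the guaiacol-type phenoxide displaces Ph3P=O from 6 in an SN2 step with inversion, so each R carbinol carbon becomes an S ether carbon; low temperature and a weakly polar medium disfavour ionisation of the activated allylic C–O bond, and joining two units should raise the enantiomeric purity of the twofold-symmetric ether above that of 5 by statistical amplification.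

Step 5
Reactants: 7 1,2-bis{3-methoxy-4-[(1S)-3-methylcyclopent-2-en-1-yl]oxyphenyl}ethane
Product: 9 4,4'-(ethane-1,2-diyl)bis{2-methoxy-6-[(1R)-1-methylcyclopent-2-en-1-yl]phenol}, via bis-dienone 8 (not isolated)
Conditions: Eu(fod)3 (20 mol %), degassed PhMe, 80 °C, Ar, base-washed glassware
Reagents that add atoms: none
Why: In each half the O–C bond of the ether breaks while aromatic C3 bonds to the methyl-bearing alkene carbon through a six-membered cyclic transition state ([3,3]-sigmatropic shift), giving dienone 8, which enolises to the phenol. The closest known reaction type is the thermal or Eu(fod)3-catalysed aromatic Claisen rearrangement of enantioenriched cycloalkenyl aryl ethers and of prenyl-type aryl ethers, the latter already creating quaternary benzylic carbons; here it is run twice in one molecule. No ring is formed. Each new stereocentre C1' is controlled by the ether carbon, because the five-membered ring lets the aryl group leave and arrive only on the same face, so the S carbinol carbon is translated into the arrangement labelled R in 9, which is the one labelled S in the target once C5' is CMe2. Site selectivity is built in: C1 is blocked by OMe and C5 by the bridge, so a shift to either gives a dienone that cannot enolise and can only revert. The step needs the concerted path to outrun heterolysis to the methylcyclopentenyl cation (elimination, stereochemical leakage, C-alkylation through the secondary allyl terminus), and this is served by a mild oxophilic europium centre chelated by the two neighbouring oxygens, a hydrocarbon solvent and strict exclusion of acid.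

Step 6
Reactants: 9 4,4'-(ethane-1,2-diyl)bis{2-methoxy-6-[(1R)-1-methylcyclopent-2-en-1-yl]phenol}
Product: 10 1,2-bis{3,4-dimethoxy-5-[(1R)-1-methylcyclopent-2-en-1-yl]phenyl}ethane
Conditions: MeI, K2CO3, DMF, rt (crude 9 used at once)
Reagents that add atoms: iodomethane, CI
Why: Williamson O-methylation of the hindered phenoxide with a small electrophile, run directly on crude 9 because the free phenol could add to the neighbouring C2'=C3' bond under acid and would not survive the oxidant of step 7; no stereocentre is touched.

Step 7
Reactants: 10 1,2-bis{3,4-dimethoxy-5-[(1R)-1-methylcyclopent-2-en-1-yl]phenyl}ethane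
Product: 11 1,2-bis{3,4-dimethoxy-5-[(1R)-1-methyl-4-oxocyclopent-2-en-1-yl]phenyl}ethane
Conditions: CrO3, 3,5-dimethylpyrazole, CH2Cl2, −20 °C
Reagents that add atoms: chromium trioxide, O=[Cr](=O)=O
Why: Allylic C–H oxidation with the CrO3·3,5-dimethylpyrazole complex, a standard way from hindered cyclopentenes to cyclopentenones; C4'H2 is the only allylic CH2 because C1' is quaternary, oxygen ends at the unhindered end of the allyl system, and at low temperature the allylic position should react ahead of the bridge CH2 groups, as it does in substrates that carry benzyl ethers or aryl-bound alkyl groups.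

Step 8
Reactants: 11 1,2-bis{3,4-dimethoxy-5-[(1R)-1-methyl-4-oxocyclopent-2-en-1-yl]phenyl}ethane
Product: 12 1,2-bis{3,4-dimethoxy-5-[(1R)-1,5,5-trimethyl-4-oxocyclopent-2-en-1-yl]phenyl}ethane
Conditions: NaH (excess), MeI (excess), THF–DMF, 0 °C to rt
Reagents that add atoms: iodomethane, CI
Why: Exhaustive alpha'-alkylation of a cross-conjugated enolate, known for 4-aryl-4-methylcyclopent-2-enones; C5'H2 is the only enolisable position because the gamma carbon C1' is quaternary, so both methyl groups can only enter between the carbonyl and C1', the enone beta carbon is shielded by C1' against Michael self-addition, and C1' cannot epimerise.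

Step 9
Reactants: 12 1,2-bis{3,4-dimethoxy-5-[(1R)-1,5,5-trimethyl-4-oxocyclopent-2-en-1-yl]phenyl}ethane
Product: 13 1,2-bis{3,4-dimethoxy-5-[(1R)-1,2,2-trimethyl-3-oxocyclopentyl]phenyl}ethane
Conditions: H2 (1 atm), 10% Pd/C, EtOAc, rt
Reagents that add atoms: none
Why: Catalytic hydrogenation of the conjugated C=C, under which the ketones, arenes and methyl ethers are inert and no new stereocentre arises.

Step 10
Reactants: 13 1,2-bis{3,4-dimethoxy-5-[(1R)-1,2,2-trimethyl-3-oxocyclopentyl]phenyl}ethane
Product: 15 1,2-bis{3,4-dimethoxy-5-[(1S)-1,2,2-trimethylcyclopentyl]phenyl}ethane, via bis-hydrazone 14 (not isolated)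
Conditions: N2H4·H2O, KOH, diethylene glycol, 130 °C, then 200 °C with removal of water
Reagents that add atoms: none
Why: Wolff–Kishner reduction in the Huang-Minlon form through 14, the established deoxygenation of hindered 2,2,3-trisubstituted 3-arylcyclopentanones, which hold no epimerisable centre; partial loss of O-methyl groups in hot KOH would be harmless because step 11 removes them all.

Step 11
Reactants: 15 1,2-bis{3,4-dimethoxy-5-[(1S)-1,2,2-trimethylcyclopentyl]phenyl}ethane
Product: 17 5,5'-(ethane-1,2-diyl)bis{3-[(1S)-1,2,2-trimethylcyclopentyl]benzene-1,2-diol} (target), via bis-bromoborole 16 (not isolated)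
Conditions: BBr3, CH2Cl2, −78 °C to rt; then H2O, under Ar
Reagents that add atoms: none
Why: Lewis-acid cleavage of aryl methyl ethers, in which BBr3 binds each OMe, bromide removes the methyl group by SN2 and the cyclic boron catecholate 16 is hydrolysed on work-up; the all-carbon stereocentres are untouched and the air-sensitive bis-catechol is handled under argon.

Compound list
1 | 4-(benzyloxy)-3-methoxybenzaldehyde (O-benzylvanillin) | COc1cc(C=O)ccc1OCc1ccccc1 | starting material
2 | (E)-1,2-bis[4-(benzyloxy)-3-methoxyphenyl]ethene | COc1cc(/C=C/c2ccc(OCc3ccccc3)c(OC)c2)ccc1OCc1ccccc1 | intermediate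
3 | 4,4'-(ethane-1,2-diyl)bis(2-methoxyphenol) | COc1cc(CCc2ccc(O)c(OC)c2)ccc1O | intermediate
4 | 3-methylcyclopent-2-en-1-one | CC1=CC(=O)CC1 | starting material
5 | (R)-3-methylcyclopent-2-en-1-ol | O[C@H]1C=C(C)CC1 | intermediate
6 | {[(1R)-3-methylcyclopent-2-en-1-yl]oxy}triphenylphosphonium ion (not isolated) | c1ccc(cc1)[P+](c1ccccc1)(c1ccccc1)O[C@H]1C=C(C)CC1 | intermediate
7 | 1,2-bis{3-methoxy-4-[(1S)-3-methylcyclopent-2-en-1-yl]oxyphenyl}ethane (key-step precursor) | COc1cc(CCc2ccc(O[C@@H]3C=C(C)CC3)c(OC)c2)ccc1O[C@@H]1C=C(C)CC1 | intermediate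
8 | 4,4'-(ethane-1,2-diyl)bis{2-methoxy-6-[(1R)-1-methylcyclopent-2-en-1-yl]cyclohexa-2,4-dien-1-one}, both halves drawn at the dienone stage, transient ring CH centre not specified (not isolated) | O=C1C(OC)=CC(CCC2=CC([C@@]3(C)C=CCC3)C(=O)C(OC)=C2)=CC1[C@@]1(C)C=CCC1 | intermediate
9 | 4,4'-(ethane-1,2-diyl)bis{2-methoxy-6-[(1R)-1-methylcyclopent-2-en-1-yl]phenol} (key-step product) | COc1cc(CCc2cc(OC)c(O)c([C@@]3(C)C=CCC3)c2)cc([C@@]2(C)C=CCC2)c1O | intermediate
10 | 1,2-bis{3,4-dimethoxy-5-[(1R)-1-methylcyclopent-2-en-1-yl]phenyl}ethane | COc1cc(CCc2cc(OC)c(OC)c([C@@]3(C)C=CCC3)c2)cc([C@@]2(C)C=CCC2)c1OC | intermediate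
11 | 1,2-bis{3,4-dimethoxy-5-[(1R)-1-methyl-4-oxocyclopent-2-en-1-yl]phenyl}ethane | COc1cc(CCc2cc(OC)c(OC)c([C@@]3(C)C=CC(=O)C3)c2)cc([C@@]2(C)C=CC(=O)C2)c1OC | intermediate
12 | 1,2-bis{3,4-dimethoxy-5-[(1R)-1,5,5-trimethyl-4-oxocyclopent-2-en-1-yl]phenyl}ethane | COc1cc(CCc2cc(OC)c(OC)c([C@@]3(C)C=CC(=O)C3(C)C)c2)cc([C@@]2(C)C=CC(=O)C2(C)C)c1OC | intermediate
13 | 1,2-bis{3,4-dimethoxy-5-[(1R)-1,2,2-trimethyl-3-oxocyclopentyl]phenyl}ethane | COc1cc(CCc2cc(OC)c(OC)c([C@@]3(C)CCC(=O)C3(C)C)c2)cc([C@@]2(C)CCC(=O)C2(C)C)c1OC | intermediate
14 | bis-hydrazone of 13, C=N geometry not specified (not isolated) | COc1cc(CCc2cc(OC)c(OC)c([C@@]3(C)CCC(=NN)C3(C)C)c2)cc([C@@]2(C)CCC(=NN)C2(C)C)c1OC | intermediate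
15 | 1,2-bis{3,4-dimethoxy-5-[(1S)-1,2,2-trimethylcyclopentyl]phenyl}ethane | COc1cc(CCc2cc(OC)c(OC)c([C@@]3(C)CCCC3(C)C)c2)cc([C@@]2(C)CCCC2(C)C)c1OC | intermediate
16 | 6,6'-(ethane-1,2-diyl)bis{2-bromo-4-[(1S)-1,2,2-trimethylcyclopentyl]-1,3,2-benzodioxaborole} (not isolated) | BrB1Oc2cc(CCc3cc4OB(Br)Oc4c([C@@]4(C)CCCC4(C)C)c3)cc([C@@]3(C)CCCC3(C)C)c2O1 | intermediate
17 | 5,5'-(ethane-1,2-diyl)bis{3-[(1S)-1,2,2-trimethylcyclopentyl]benzene-1,2-diol} | CC1(C)CCC[C@]1(C)c1cc(CCc2cc(O)c(O)c([C@@]3(C)CCCC3(C)C)c2)cc(O)c1O | target

Total step count: 11.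
Longest linear sequence: 10 steps (1, 2, 4–11, from compound 1). The branch from 4 adds step 3.

Steps most likely to fail

1. Step 5 (key step).
- What may go wrong: heterolysis of the allylic C–O bond may outrun the concerted shift. Elimination, loss of stereochemical fidelity or C-alkylation through the secondary allyl terminus would then take over. The freed phenol may also add to the new double bond.
- Fallback (sets out from 3 and 4, comes back at 11): the aryl–C1' bonds are made by asymmetric conjugate addition instead of by rearrangement.
- Bromination of 3 ortho to each hydroxyl (Br2, AcOH; the para position is blocked) gives 4,4'-(ethane-1,2-diyl)bis(2-bromo-6-methoxyphenol) F1.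
- O-Methylation (MeI, K2CO3, DMF) gives 1,2-bis(3-bromo-4,5-dimethoxyphenyl)ethane F2.
- Lithiation–borylation (n-BuLi, THF, −78 °C; B(OiPr)3; dilute acid) gives the bis(boronic acid) F3.
- Palladium-catalysed conjugate addition of F3 to an excess of 4 follows, with Pd(OCOCF3)2, (R)-4-tert-butyl-2-(pyridin-2-yl)-4,5-dihydrooxazole, NH4PF6 and H2O in ClCH2CH2Cl at 40–60 °C. It should give 1,2-bis{3,4-dimethoxy-5-[(1S)-1-methyl-3-oxocyclopentyl]phenyl}ethane F4.
- The R ligand is chosen because its S antipode is known to give R ketones with simple arylboronic acids. The ortho methoxy group is expected to slow this coupling.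
- Kinetic enolisation away from C1' (LDA, TMSCl, THF, −78 °C) gives the bis(trimethylsilyl enol ether) F5.
- Saegusa–Ito dehydrogenation (Pd(OAc)2, MeCN) then gives 11. Desaturation can only run away from the quaternary carbon, so the CH2 between carbonyl and C1' is left for step 8.

2. Step 4.
- What may go wrong: the activated allylic alcohol may ionise before displacement. This would bring incomplete inversion, attack with allylic shift or elimination. The second etherification may also stall.
- Fallback (sets out from 4 and 3, comes back at 7): the C–O bond is made with net retention by Tsuji–Trost O-allylation instead of by SN2 inversion.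
- Reduction of 4 with (R)-Me-CBS oxazaborolidine (C18H20BNO) and BH3·SMe2 gives (S)-3-methylcyclopent-2-en-1-ol F6.
- Methyl chloroformate and pyridine give methyl (S)-3-methylcyclopent-2-en-1-yl carbonate F7.
- Treatment of 3 with F7, Pd2(dba)3·CHCl3 and 1,2-bis(diphenylphosphino)ethane in THF at 0 °C to rt should give 7.
- Ionisation and phenoxide attack both occur anti to the metal, a double inversion. The phenoxide takes the less hindered secondary allyl terminus.

3. Step 7.
- What may go wrong: hydrogen abstraction at the benzylic bridge may compete with the allylic position. The second oxidation may stall, or the electron-rich arenes may suffer oxidative damage.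
- Fallback (sets out from 10, comes back at 11): oxo-transfer by chromium is replaced by a two-electron organometallic C–H acetoxylation followed by adjustment of the oxidation level.
- Pd(OAc)2 (10 mol %), 1,4-benzoquinone, AcOH, 50 °C should give the bis(allylic acetate) F8, epimeric at C4'.
- The C–H bond is broken only after the alkene has bound to divalent palladium, so the bridge CH2 groups cannot take part. Acetate enters at the unhindered C4' end.
- Methanolysis (K2CO3, MeOH) gives the bis(allylic alcohol) F9, and MnO2 in CH2Cl2 oxidises it to 11, which erases the C4' centres.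

Further compounds
F1 | step 5 | 4,4'-(ethane-1,2-diyl)bis(2-bromo-6-methoxyphenol) | COc1cc(CCc2cc(Br)c(O)c(OC)c2)cc(Br)c1O
F2 | step 5 | 1,2-bis(3-bromo-4,5-dimethoxyphenyl)ethane | COc1cc(CCc2cc(Br)c(OC)c(OC)c2)cc(Br)c1OC
F3 | step 5 | [ethane-1,2-diylbis(2,3-dimethoxy-5,1-phenylene)]diboronic acid | COc1cc(CCc2cc(B(O)O)c(OC)c(OC)c2)cc(B(O)O)c1OC
F4 | step 5 | 1,2-bis{3,4-dimethoxy-5-[(1S)-1-methyl-3-oxocyclopentyl]phenyl}ethane | COc1cc(CCc2cc(OC)c(OC)c([C@@]3(C)CCC(=O)C3)c2)cc([C@@]2(C)CCC(=O)C2)c1OC
F5 | step 5 | 1,2-bis{3,4-dimethoxy-5-[(1S)-1-methyl-3-(trimethylsilyloxy)cyclopent-3-en-1-yl]phenyl}ethane | COc1cc(CCc2cc(OC)c(OC)c([C@@]3(C)CC=C(O[Si](C)(C)C)C3)c2)cc([C@@]2(C)CC=C(O[Si](C)(C)C)C2)c1OC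
F6 | step 4 | (S)-3-methylcyclopent-2-en-1-ol | O[C@@H]1C=C(C)CC1
F7 | step 4 | methyl (S)-3-methylcyclopent-2-en-1-yl carbonate | COC(=O)O[C@@H]1C=C(C)CC1
F8 | step 7 | 1,2-bis{5-[(1R)-4-acetoxy-1-methylcyclopent-2-en-1-yl]-3,4-dimethoxyphenyl}ethane, epimers at C4' | COc1cc(CCc2cc(OC)c(OC)c([C@@]3(C)C=CC(OC(C)=O)C3)c2)cc([C@@]2(C)C=CC(OC(C)=O)C2)c1OC
F9 | step 7 | 1,2-bis{5-[(1R)-4-hydroxy-1-methylcyclopent-2-en-1-yl]-3,4-dimethoxyphenyl}ethane, epimers at C4' | COc1cc(CCc2cc(OC)c(OC)c([C@@]3(C)C=CC(O)C3)c2)cc([C@@]2(C)C=CC(O)C2)c1OC
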